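The isoflavone is disconnected at C3–C1′, the bond that nature forms by an aryl shift. Ring B is first parked on C2: the precursor is a racemic flavanone, made from an acetophenone and 3,4,5-trimethoxybenzaldehyde. The key step copies isoflavone synthase. Iodine(III) activates C3 through the C4 enol, ring B migrates from C2 to C3, and loss of H-3 gives the chromone. One operation thus joins ring B to C3 of the chromone half, cuts the temporary C2–C1′ bond and sets the C2=C3 oxidation level. It exploits the O1–C2–C3–C4(=O) array of ring C: O1 stabilises the cation left at C2, C4=O makes C3 nucleophilic, and the 4′-methoxy group of ring B supports the bridged transition state.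

Key step: step 4

Remark: the target has no stereocentre and no hindered axis, so it is achiral and needs no enantiocontrol; the only stereocentre of the route (C2 of 7) is carried as the racemate and is erased in step 4.

Step 1
Reactants: 1 1-[2,4-bis(benzyloxy)-6-hydroxyphenyl]ethan-1-one
Product: 3 1-[2,4-bis(benzyloxy)-3,6-dihydroxyphenyl]ethan-1-one, via aryl sulfate salt 2 (not isolated)
Conditions: K2S2O8 (1.1 equiv), 10% aq NaOH, pyridine, 5 °C to rt; then aq HCl to pH 1, 80 °C
Reagents that add atoms: potassium persulfate, [K+].[K+].[O-]S(=O)(=O)OOS(=O)(=O)[O-]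
Why: In this Elbs persulfate oxidation the phenoxide of 1 attacks the peroxide oxygen through C3, the free position para to the 6-OH, and acid hydrolysis of the aryl sulfate 2 should release the new phenol while the benzyl ethers and the methyl ketone survive.

Step 2
Reactants: 3 1-[2,4-bis(benzyloxy)-3,6-dihydroxyphenyl]ethan-1-one
Product: 4 1-[2,4-bis(benzyloxy)-6-hydroxy-3-methoxyphenyl]ethan-1-one
Conditions: MeI (1.05 equiv), K2CO3 (1.1 equiv), acetone, reflux, under N2
Reagents that add atoms: methyl iodide, CI
Why: In this Williamson ether synthesis the 6-OH is held in a hydrogen bond to the acetyl C=O and stays inert, so one equivalent of MeI should alkylate only the 3-OH.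

Step 3
Reactants: 4 1-[2,4-bis(benzyloxy)-6-hydroxy-3-methoxyphenyl]ethan-1-one; 5 3,4,5-trimethoxybenzaldehyde
Product: 7 (±)-5,7-bis(benzyloxy)-6-methoxy-2-(3,4,5-trimethoxyphenyl)chroman-4-one, via chalcone 6 (not isolated)
Conditions: KOH (5 equiv), EtOH, rt; then AcOH to pH 7, NaOAc, EtOH–H2O, reflux
Reagents that add atoms: none
Why: Claisen–Schmidt condensation gives the (E)-chalcone 6, and after neutralisation the free 6-OH closes ring C by a reversible 6-endo-trig oxa-Michael addition that the flanking 2-benzyloxy group favours by twisting the enone out of conjugation, the new C2 stereocentre being formed without control as the racemate because step 4 erases it.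

Step 4
Reactants: 7 (±)-5,7-bis(benzyloxy)-6-methoxy-2-(3,4,5-trimethoxyphenyl)chroman-4-one
Product: 8 5,7-bis(benzyloxy)-6-methoxy-3-(3,4,5-trimethoxyphenyl)-4H-chromen-4-one
Conditions: PhI(OH)OTs (1.2 equiv), MeCN, reflux, under N2
Reagents that add atoms: none
Why: This is the oxidative 1,2-aryl migration of a flavanone with [hydroxy(tosyloxy)iodo]benzene, a known hypervalent iodine route from flavanones to isoflavones and the laboratory counterpart of the isoflavone synthase reaction. The acidic reagent promotes enolisation of C4=O, the enol attacks iodine(III) through C3 on the face away from the C2 aryl group, and in the diaxial conformer of this transient trans 3-iodanyl ketone the C2–C1′ bond lies antiperiplanar to C3–I. Loss of iodobenzene is assisted by ring B through a phenonium-like bridge, so C1′ ends on C3, the charge arrives at C2 as an O1-stabilised oxocarbenium ion, and loss of H-3 gives the 4H-chromen-4-one. No lasting ring is closed (the three-membered bridge is only transient) and no stereocentre is created, while the C2 centre of 7 is erased, which is why the racemate serves. Migration must win over loss of H-2 without a shift, over substitution at C3 by tosylate and over contraction of ring C: the trans relation places ring B and not H-2 anti to iodine, the 4′-methoxy group and O1 lower the barrier of the shift, and acetonitrile offers no alcohol that could add to C4 and trigger migration of ring A. All phenols are masked (O1 in the ring, O5 and O7 as benzyl ethers), so iodine(III) finds no free phenol to oxidise.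

Step 5
Reactants: 8 5,7-bis(benzyloxy)-6-methoxy-3-(3,4,5-trimethoxyphenyl)-4H-chromen-4-one
Product: 9 5,7-dihydroxy-6-methoxy-3-(3,4,5-trimethoxyphenyl)-4H-chromen-4-one
Conditions: H2 (1 atm), 10% Pd/C, EtOAc–MeOH, rt, stopped after two equivalents of H2
Reagents that add atoms: none
Why: Catalytic hydrogenolysis should cleave both aryl benzyl ethers under neutral conditions faster than it reduces the conjugated C2=C3 bond, leaving the four methyl ethers untouched and giving no chance for ring opening that could move the 6-methoxy group to C8.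

Compound list
1 | 1-[2,4-bis(benzyloxy)-6-hydroxyphenyl]ethan-1-one (2,4-dibenzyl ether of phloroacetophenone, a catalogue compound) | CC(=O)c1c(O)cc(OCc2ccccc2)cc1OCc1ccccc1 | starting material
2 | potassium 3-acetyl-2,6-bis(benzyloxy)-4-hydroxyphenyl sulfate | CC(=O)c1c(O)cc(OCc2ccccc2)c(OS(=O)(=O)[O-])c1OCc1ccccc1.[K+] | intermediate
3 | 1-[2,4-bis(benzyloxy)-3,6-dihydroxyphenyl]ethan-1-one | CC(=O)c1c(O)cc(OCc2ccccc2)c(O)c1OCc1ccccc1 | intermediate
4 | 1-[2,4-bis(benzyloxy)-6-hydroxy-3-methoxyphenyl]ethan-1-one | CC(=O)c1c(O)cc(OCc2ccccc2)c(OC)c1OCc1ccccc1 | intermediate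
5 | 3,4,5-trimethoxybenzaldehyde | COc1cc(C=O)cc(OC)c1OC | starting material
6 | (E)-1-[2,4-bis(benzyloxy)-6-hydroxy-3-methoxyphenyl]-3-(3,4,5-trimethoxyphenyl)prop-2-en-1-one | COc1cc(/C=C/C(=O)c2c(O)cc(OCc3ccccc3)c(OC)c2OCc2ccccc2)cc(OC)c1OC | intermediate
7 | (±)-5,7-bis(benzyloxy)-6-methoxy-2-(3,4,5-trimethoxyphenyl)chroman-4-one (racemic at C2) | COc1cc(C2CC(=O)c3c(OCc4ccccc4)c(OC)c(OCc4ccccc4)cc3O2)cc(OC)c1OC | intermediate
8 | 5,7-bis(benzyloxy)-6-methoxy-3-(3,4,5-trimethoxyphenyl)-4H-chromen-4-one | COc1cc(-c2coc3cc(OCc4ccccc4)c(OC)c(OCc4ccccc4)c3c2=O)cc(OC)c1OC | intermediate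
9 | 5,7-dihydroxy-6-methoxy-3-(3,4,5-trimethoxyphenyl)-4H-chromen-4-one (achiral) | COc1cc(-c2coc3cc(O)c(OC)c(O)c3c2=O)cc(OC)c1OC | target

Total step count: 5. Longest linear sequence: 5 steps (1 → 3 → 4 → 7 → 8 → 9).

Steps most likely to fail

Step 4. Three processes may compete with the shift: dehydrogenation across C2–C3 without migration, displacement of the C3 iodane by tosylate, and attack of iodine(III) on the electron-rich rings A and B. The fallback replaces the rearrangement by a cross-coupling. It sets out from 4 and comes back at 8.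
- Condensation of 4 with N,N-dimethylformamide dimethyl acetal (toluene, 95 °C) should give the enaminone (E)-1-[2,4-bis(benzyloxy)-6-hydroxy-3-methoxyphenyl]-3-(dimethylamino)prop-2-en-1-one F1.
- Iodine in MeOH at rt should iodinate the α-carbon and close ring C with loss of dimethylamine, giving 5,7-bis(benzyloxy)-3-iodo-6-methoxy-4H-chromen-4-one F2.
- Suzuki–Miyaura coupling of F2 with 3,4,5-trimethoxyphenylboronic acid (Pd(dppf)Cl2, K2CO3, dioxane–H2O, 80 °C) forms the same C3–C1′ bond and delivers 8.

Step 1. The risks are low conversion of the poorly soluble phenoxide, over-oxidation of the hydroquinone as it forms, and partial loss of a benzyl group during the acid hydrolysis. The fallback replaces the persulfate oxidation by a dearomatisation–rearomatisation sequence. It sets out from 1 and comes back at 4, so that 3 and step 2 are bypassed.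
- PhI(OAc)2 (2.2 equiv) in MeOH at 0 °C should methoxylate the free para position twice, giving the quinone monoketal 2-acetyl-3,5-bis(benzyloxy)-4,4-dimethoxycyclohexa-2,5-dien-1-one F3.
- Reductive aromatisation (Zn, AcOH, rt) with loss of one methanol should give 4.

Step 3. Ring closure may stay incomplete because the oxa-Michael addition is an equilibrium, and retro-aldol cleavage may set in on long heating. The fallback runs the aryl shift on the open chain, so no flavanone is needed. It sets out from 6, now isolated after the KOH stage, and comes back at 8, so that 7 and step 4 are bypassed.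
- Acetylation (Ac2O, pyridine, rt) should give the chalcone acetate 2-[(E)-3-(3,4,5-trimethoxyphenyl)prop-2-enoyl]-3,5-bis(benzyloxy)-4-methoxyphenyl acetate F4.
- Tl(NO3)3·3H2O in MeOH–HC(OMe)3 at rt should bring about oxythallation and the 1,2-aryl shift from Cβ to Cα, giving the acetal (±)-2-[3,3-dimethoxy-2-(3,4,5-trimethoxyphenyl)propanoyl]-3,5-bis(benzyloxy)-4-methoxyphenyl acetate F5.
- NaOMe in MeOH should remove the acetate to give the phenol (±)-1-[2,4-bis(benzyloxy)-6-hydroxy-3-methoxyphenyl]-3,3-dimethoxy-2-(3,4,5-trimethoxyphenyl)propan-1-one F6.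
- Dilute HCl at 50 °C should cyclise F6 with loss of two methanol molecules to give 8.

Further compounds
F1 | step 4 | (E)-1-[2,4-bis(benzyloxy)-6-hydroxy-3-methoxyphenyl]-3-(dimethylamino)prop-2-en-1-one | CN(C)/C=C/C(=O)c1c(O)cc(OCc2ccccc2)c(OC)c1OCc1ccccc1
F2 | step 4 | 5,7-bis(benzyloxy)-3-iodo-6-methoxy-4H-chromen-4-one | O=c1c(I)coc2cc(OCc3ccccc3)c(OC)c(OCc3ccccc3)c12
F3 | step 1 | 2-acetyl-3,5-bis(benzyloxy)-4,4-dimethoxycyclohexa-2,5-dien-1-one | CC(=O)C1=C(OCc2ccccc2)C(OC)(OC)C(OCc2ccccc2)=CC1=O
F4 | step 3 | 2-[(E)-3-(3,4,5-trimethoxyphenyl)prop-2-enoyl]-3,5-bis(benzyloxy)-4-methoxyphenyl acetate | COc1cc(/C=C/C(=O)c2c(OC(C)=O)cc(OCc3ccccc3)c(OC)c2OCc2ccccc2)cc(OC)c1OC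
F5 | step 3 | (±)-2-[3,3-dimethoxy-2-(3,4,5-trimethoxyphenyl)propanoyl]-3,5-bis(benzyloxy)-4-methoxyphenyl acetate | COC(OC)C(c1cc(OC)c(OC)c(OC)c1)C(=O)c1c(OC(C)=O)cc(OCc2ccccc2)c(OC)c1OCc1ccccc1
F6 | step 3 | (±)-1-[2,4-bis(benzyloxy)-6-hydroxy-3-methoxyphenyl]-3,3-dimethoxy-2-(3,4,5-trimethoxyphenyl)propan-1-one | COC(OC)C(c1cc(OC)c(OC)c(OC)c1)C(=O)c1c(O)cc(OCc2ccccc2)c(OC)c1OCc1ccccc1
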